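**Plan**

- Labels: ring A carries its free hydroxyl at position 1, the chain at position 3 and the ether oxygen at position 5. Ring B carries B1–OAr, B2–H, B3–OH, B4–H, B5–chain and B6–OH. A (CH2)14 chain from position 3 of ring A to B5 completes the 21-membered ring.
- Enabling feature: ring B is a para-hydroquinone (B3–O, B6–O) whose B6 hydroxyl lies between the aryloxy carbon B1 and the chain carbon B5. A carbene/alkyne/CO benzannulation leaves exactly this array when B6 is the CO carbon.
- Retrosynthesis: cut the two O–CH3 bonds, then ring B at B2–B3, B1–B6 and B5–B6 (which also opens the macrocycle) to an alkenyl(methoxy)carbene chromium complex tethered to an aryl ethynyl ether. Then cut the alkenyl C=C (aldol condensation), the O–C(sp) bond (via trichloroethylene) and the aryl–CH2 bond at position 3 of ring A (Negishi coupling).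
- Forward: ring A is bought and the C15 chain of pentadecanolide is attached at its position 3. The phenol at position 5 becomes the ethynyl ether, and the chain end is oxidised and condensed with the methyl carbene complex. Ring B and the macrocycle then form together, and demethylation finishes the route.
- Stereochemistry: the target has no stereocentre and no configured double bond. The E alkene of the carbene complex is set in the condensation and disappears into ring B.

Key step: step 11

Remark: in the SMILES of the π-complexes 19 and 20 the Cr(CO)3 fragment is written as a dot-joined component.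

**Route**

Step 1
Reactants: 1 3-bromo-5-methoxyphenol
Product: 2 3-bromo-5-methoxyphenyl pivalate
Conditions: PivCl, Et3N, DMAP (cat.), CH2Cl2, 0 °C → rt
Reagents that add atoms: pivaloyl chloride, CC(C)(C)C(Cl)=O
Why: DMAP-catalysed O-acylation masks the acidic phenol that would quench the alkylzinc reagent of step 4, and the hindered pivalate is inert to organozinc halides and to palladium.

Step 2
Reactants: 3 pentadecanolide
Product: 4 methyl 15-hydroxypentadecanoate
Conditions: MeOH, H2SO4 (cat.), reflux
Reagents that add atoms: methanol, CO
Why: Acid-catalysed transesterification (Fischer-type methanolysis) opens the unstrained macrolactone, and the large excess of methanol holds the equilibrium on the side of the open hydroxy ester.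

Step 3
Reactants: 4 methyl 15-hydroxypentadecanoate
Product: 5 methyl 15-iodopentadecanoate
Conditions: I2, PPh3, imidazole, CH2Cl2, 0 °C → rt
Reagents that add atoms: iodine, II
Why: Appel-type iodination converts the primary alcohol by SN2 displacement of the oxyphosphonium group, and the methyl ester is inert.

Step 4
Reactants: 5 methyl 15-iodopentadecanoate; 2 3-bromo-5-methoxyphenyl pivalate
Product: 7 methyl 15-[3-methoxy-5-(pivaloyloxy)phenyl]pentadecanoate, via alkylzinc iodide 6 (not isolated)
Conditions: Zn dust, LiCl, THF, 40 °C; then 2, PdCl2(dppf) (3 mol %), THF, 60 °C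
Reagents that add atoms: none
Why: Knochel-type zinc insertion into the primary iodide tolerates the ester, and Negishi coupling with PdCl2(dppf), reduced in the flask to zerovalent palladium, joins the primary alkylzinc to the aryl bromide because the wide-bite-angle ligand favours reductive elimination over β-hydride elimination while the pivalate is untouched.

Step 5
Reactants: 7 methyl 15-[3-methoxy-5-(pivaloyloxy)phenyl]pentadecanoate
Product: 8 3-(15-hydroxypentadecyl)-5-methoxyphenol
Conditions: LiAlH4, THF, 0 °C → rt; then 1 M HCl
Reagents that add atoms: none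
Why: LiAlH4 reduces the methyl ester to the primary alcohol and at the same time cleaves the aryl pivalate reductively, so that one operation uncovers both hydroxyl groups.

Step 6
Reactants: 8 3-(15-hydroxypentadecyl)-5-methoxyphenol; 9 trichloroethylene
Product: 10 15-{3-[(E)-1,2-dichloroethenyloxy]-5-methoxyphenyl}pentadecan-1-ol
Conditions: K2CO3, DMF, 70 °C
Reagents that add atoms: none
Why: K2CO3 dehydrochlorinates trichloroethylene to dichloroacetylene, to which the phenoxide adds in an anti sense (nucleophilic vinylation) to give the E-dichlorovinyl ether, whereas the aliphatic alcohol is not deprotonated by carbonate and stays free.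

Step 7
Reactants: 10 15-{3-[(E)-1,2-dichloroethenyloxy]-5-methoxyphenyl}pentadecan-1-ol
Product: 12 15-[3-(ethynyloxy)-5-methoxyphenyl]pentadecan-1-ol, via dilithium alkoxide acetylide 11 (not isolated)
Conditions: n-BuLi (3.3 equiv), THF, −78 → −40 °C; then sat. aq. NH4Cl, −78 °C
Reagents that add atoms: none
Why: Greene-type ynol ether synthesis, in which the first equivalent of n-BuLi forms the alkoxide, the second eliminates HCl to the chloroalkynyl ether and the third effects chlorine–lithium exchange to the lithium acetylide, which is protonated cold to the terminal aryl ethynyl ether.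

Step 8
Reactants: 12 15-[3-(ethynyloxy)-5-methoxyphenyl]pentadecan-1-ol
Product: 13 15-[3-(ethynyloxy)-5-methoxyphenyl]pentadecanal
Conditions: SO3·pyridine, DMSO, Et3N, CH2Cl2, 0 °C
Reagents that add atoms: none
Why: Parikh–Doering oxidation with activated DMSO stops at the aldehyde and runs under basic, non-aqueous conditions at 0 °C, which spares the acid-labile ynol ether and the terminal alkyne C–H.

Step 9
Reactants: 14 hexacarbonylchromium, Cr(CO)6
Product: 16 pentacarbonyl(1-methoxyethylidene)chromium, via lithium acetylpentacarbonylchromate 15 (not isolated)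
Conditions: MeLi, Et2O, 0 °C → rt; then Me3OBF4, H2O, 0 °C
Reagents that add atoms: methyllithium, [Li]C; trimethyloxonium tetrafluoroborate, C[O+](C)C.F[B-](F)(F)F
Why: Fischer carbene synthesis, in which MeLi adds to a CO ligand of Cr(CO)6 to give the acylchromate, whose oxygen is then methylated by the Meerwein salt.

Step 10
Reactants: 13 15-[3-(ethynyloxy)-5-methoxyphenyl]pentadecanal; 16 pentacarbonyl(1-methoxyethylidene)chromium
Product: 18 pentacarbonyl{(2E)-17-[3-(ethynyloxy)-5-methoxyphenyl]-1-methoxyheptadec-2-en-1-ylidene}chromium, via silylated aldol adduct 17 (not isolated)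
Conditions: Et3N, Me3SiCl, Et2O, rt, dark, Ar
Reagents that add atoms: none
Why: Aumann-type aldol condensation, in which Et3N deprotonates the acidic α-methyl group of 16, the enolate adds to the aldehyde, Me3SiCl traps the aldolate as 17 and E1cB loss of silanolate gives the conjugated E-alkenyl complex, all at room temperature and thus below the temperature at which chromium loses CO and could engage the ethynyl ether.

Step 11
Reactants: 18 pentacarbonyl{(2E)-17-[3-(ethynyloxy)-5-methoxyphenyl]-1-methoxyheptadec-2-en-1-ylidene}chromium
Product: 21 macrocyclic diaryl ether bearing the free B6 hydroxyl and two methyl ethers (at B3 and on ring A), via dienylketene Cr(CO)3 complex 19 (not isolated), via arene Cr(CO)3 complex 20 (not isolated)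
Conditions: THF (slow addition of 18, final 0.002 M), 65 °C, Ar; then air, light, Et2O, rt
Reagents that add atoms: none
Why: Proposed new method: loss of one CO from 18 on heating lets the tethered ethynyl ether bind chromium and insert into the Cr=C bond with its unsubstituted, nucleophilic carbon (B2) joining the electrophilic carbene carbon (B3), after which CO insertion at the aryloxy-bearing carbon (B1–B6) gives dienylketene complex 19, 6π-electrocyclisation joins B6 to the vinyl β-carbon B5 and tautomerisation gives the chromium-bound 4-methoxyphenol 20, from which air removes Cr(CO)3. The closest known reaction type is the intramolecular Dötz benzannulation of alkenyl(methoxy)carbene chromium complexes that carry an ordinary terminal alkyne on a tether from the vinyl β-carbon and give meta-bridged phenols; an aryl ethynyl ether as the tethered alkyne has not been shown in this mode. The macrocycle closes in the alkyne insertion as a 23-membered ring (end-to-end closure on the metal through a strain-free chain) and contracts to the 21-membered ring when ring B closes by the six-electron electrocyclisation of the dienylketene. No stereocentre is formed, and the E alkene of 18 ends up inside ring B. The step needs one orientation of insertion, which the size of the aryloxy group against hydrogen and the donor polarisation of the ynol ether both direct so that OAr lands next to the CO-derived carbon, and it needs ring closure to beat oligomerisation, which slow addition into hot THF at about 0.002 M and the flexible fourteen-methylene tether secure. Because the tether leaves from the vinyl β-carbon, only the meta-bridged arene with the new hydroxyl between the two bridgeheads (B1, B6, B5) can result, and an alkenyl chromium complex in THF is the combination that favours phenol formation over cyclopentannulation.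

Step 12
Reactants: 21 macrocyclic diaryl ether bearing the free B6 hydroxyl and two methyl ethers (at B3 and on ring A)
Product: 22 CNP0393720 (target; free hydroxyls on ring A, at B3 and at B6)
Conditions: BBr3, CH2Cl2, −78 °C → rt; then degassed H2O, 0 °C
Reagents that add atoms: none
Why: BBr3 cleaves aryl methyl ethers by Lewis-acid complexation and bromide attack at methyl, which removes both methyl groups while the diaryl ether and the saturated tether are inert, and the degassed work-up protects the electron-rich hydroquinone from air oxidation.

**Compound list**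

1 | 3-bromo-5-methoxyphenol | COc1cc(O)cc(Br)c1 | starting material
2 | 3-bromo-5-methoxyphenyl pivalate | COc1cc(OC(=O)C(C)(C)C)cc(Br)c1 | intermediate
3 | pentadecanolide | O=C1CCCCCCCCCCCCCCO1 | starting material
4 | methyl 15-hydroxypentadecanoate | COC(=O)CCCCCCCCCCCCCCO | intermediate
5 | methyl 15-iodopentadecanoate | COC(=O)CCCCCCCCCCCCCCI | intermediate
6 | (15-methoxy-15-oxopentadecyl)zinc iodide | COC(=O)CCCCCCCCCCCCCC[Zn]I | intermediate
7 | methyl 15-[3-methoxy-5-(pivaloyloxy)phenyl]pentadecanoate | COC(=O)CCCCCCCCCCCCCCc1cc(OC)cc(OC(=O)C(C)(C)C)c1 | intermediate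
8 | 3-(15-hydroxypentadecyl)-5-methoxyphenol | COc1cc(O)cc(CCCCCCCCCCCCCCCO)c1 | intermediate
9 | trichloroethylene | ClC=C(Cl)Cl | starting material
10 | 15-{3-[(E)-1,2-dichloroethenyloxy]-5-methoxyphenyl}pentadecan-1-ol | COc1cc(O/C(Cl)=C\Cl)cc(CCCCCCCCCCCCCCCO)c1 | intermediate
11 | lithium 15-{3-[(lithioethynyl)oxy]-5-methoxyphenyl}pentadecan-1-olate | [Li]OCCCCCCCCCCCCCCCc1cc(OC)cc(OC#C[Li])c1 | intermediate
12 | 15-[3-(ethynyloxy)-5-methoxyphenyl]pentadecan-1-ol | COc1cc(OC#C)cc(CCCCCCCCCCCCCCCO)c1 | intermediate
13 | 15-[3-(ethynyloxy)-5-methoxyphenyl]pentadecanal | COc1cc(OC#C)cc(CCCCCCCCCCCCCCC=O)c1 | intermediate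
14 | hexacarbonylchromium, Cr(CO)6 | O=C=[Cr](=C=O)(=C=O)(=C=O)(=C=O)=C=O | starting material
15 | lithium acetylpentacarbonylchromate | CC([O-])=[Cr](=C=O)(=C=O)(=C=O)(=C=O)=C=O.[Li+] | intermediate
16 | pentacarbonyl(1-methoxyethylidene)chromium | COC(C)=[Cr](=C=O)(=C=O)(=C=O)(=C=O)=C=O | intermediate
17 | pentacarbonyl{17-[3-(ethynyloxy)-5-methoxyphenyl]-1-methoxy-3-(trimethylsilyloxy)heptadecylidene}chromium (racemic) | COC(CC(O[Si](C)(C)C)CCCCCCCCCCCCCCc1cc(OC)cc(OC#C)c1)=[Cr](=C=O)(=C=O)(=C=O)(=C=O)=C=O | intermediate
18 | pentacarbonyl{(2E)-17-[3-(ethynyloxy)-5-methoxyphenyl]-1-methoxyheptadec-2-en-1-ylidene}chromium | COC(/C=C/CCCCCCCCCCCCCCc1cc(OC)cc(OC#C)c1)=[Cr](=C=O)(=C=O)(=C=O)(=C=O)=C=O | intermediate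
19 | tricarbonylchromium complex of the 23-membered dienylketene (ketene on the aryloxy-bearing carbon B1, methoxy on B3, E alkene B4=B5) | C1CCCCCCCCCCCCC/C=C/C(OC)=C\C(=C=O)Oc2cc(OC)cc1c2.O=C=[Cr](=C=O)=C=O | intermediate
20 | tricarbonyl(η6-ring B)chromium complex of macrocycle 21 | COc1cc2cc(c1)Oc1cc(OC)cc(c1O)CCCCCCCCCCCCCC2.O=C=[Cr](=C=O)=C=O | intermediate
21 | 21-membered macrocyclic diaryl ether: OMe at position 1 of ring A, ether oxygen from position 5 of ring A to B1, B3–OMe, B6–OH, (CH2)14 from position 3 of ring A to B5 | COc1cc2cc(c1)Oc1cc(OC)cc(c1O)CCCCCCCCCCCCCC2 | intermediate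
22 | CNP0393720: the same macrocycle with free hydroxyls on ring A, at B3 and at B6 | Oc1cc2cc(c1)Oc1cc(O)cc(c1O)CCCCCCCCCCCCCC2 | target

**Step count and risks**

Total step count: 12. Longest linear sequence: 10 steps (pentadecanolide 3 to 22 through steps 2, 3, 4, 5, 6, 7, 8, 10, 11 and 12).

Steps most likely to fail:

1. Step 11 (macrocyclising benzannulation). The risk lies in intermolecular insertion leading to oligomers, in arrest of the sequence after insertion at a donor-stabilised aryloxy(vinyl)carbene stage without CO uptake, and in insertion with the reverse orientation. The fallback builds the diaryl ether and the macrocycle by known reactions; it sets out from 2 and comes back to the route at 22. Negishi coupling of 2 with oct-7-enylzinc bromide under PdCl2(dppf) gives 3-methoxy-5-(oct-7-en-1-yl)phenyl pivalate F1, and K2CO3 in MeOH frees 3-methoxy-5-(oct-7-en-1-yl)phenol F2. Commercial 2,6-dibromo-4-methoxyphenol is methylated (MeI, K2CO3) to 1,3-dibromo-2,5-dimethoxybenzene F3, and a single Negishi coupling with the same zinc reagent, used as the limiting component, gives 1-bromo-2,5-dimethoxy-3-(oct-7-en-1-yl)benzene F4. Ullmann coupling of F2 with F4 (CuI, picolinic acid, K3PO4, DMSO, 90 °C) gives 2,5-dimethoxy-1-[3-methoxy-5-(oct-7-en-1-yl)phenoxy]-3-(oct-7-en-1-yl)benzene F5. Ring-closing metathesis with second-generation Grubbs catalyst at high dilution gives the 21-membered cycloalkene F6 as an E/Z mixture. Hydrogenation (H2, Pd/C) gives the macrocyclic trimethyl ether F7, and BBr3 cleaves all three methyl ethers to give 22.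

2. Step 10 (aldol condensation). The risk lies in conjugate addition of the enolate of 16 to the alkenyl complex as it forms, in self-condensation of the enolisable aldehyde under amine and chlorosilane, and in slow conversion at the only temperature that the carbene and the ynol ether tolerate together. The fallback separates addition from elimination; it sets out from 13 and 16 and comes back at 18. Complex 16 is deprotonated with n-BuLi in THF at −78 °C and the lithium enolate is added to 13 that has been complexed with BF3·OEt2 at −78 °C immediately before. This gives pentacarbonyl{17-[3-(ethynyloxy)-5-methoxyphenyl]-3-hydroxy-1-methoxyheptadecylidene}chromium F8 (racemic), which is isolated and then dehydrated through its mesylate (MsCl, Et3N, CH2Cl2, 0 °C) to 18.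

3. Step 7 (ynol ether formation). The risk lies in stalling of the elimination and of the chlorine–lithium exchange when the lithium alkoxide aggregates or precipitates at −78 °C, and in hydration of the ynol ether during work-up and chromatography of a polar hydroxy compound. The fallback masks the alcohol; it sets out from 10 and comes back at 12. TBSCl and imidazole in DMF give tert-butyl({15-[3-{[(E)-1,2-dichloroethenyl]oxy}-5-methoxyphenyl]pentadecyl}oxy)dimethylsilane F9. Treatment with n-BuLi (2.2 equiv, THF, −78 °C) and then NH4Cl gives tert-butyl({15-[3-(ethynyloxy)-5-methoxyphenyl]pentadecyl}oxy)dimethylsilane F10, which can be purified as a non-polar compound, and TBAF in THF at 0 °C frees 12.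

**Further compounds**

F1 | step 11 | 3-methoxy-5-(oct-7-en-1-yl)phenyl pivalate | COc1cc(OC(=O)C(C)(C)C)cc(CCCCCCC=C)c1
F2 | step 11 | 3-methoxy-5-(oct-7-en-1-yl)phenol | COc1cc(O)cc(CCCCCCC=C)c1
F3 | step 11 | 1,3-dibromo-2,5-dimethoxybenzene | COc1cc(Br)c(OC)c(Br)c1
F4 | step 11 | 1-bromo-2,5-dimethoxy-3-(oct-7-en-1-yl)benzene | COc1cc(Br)c(OC)c(CCCCCCC=C)c1
F5 | step 11 | 2,5-dimethoxy-1-[3-methoxy-5-(oct-7-en-1-yl)phenoxy]-3-(oct-7-en-1-yl)benzene | COc1cc(CCCCCCC=C)cc(Oc2cc(OC)cc(CCCCCCC=C)c2OC)c1
F6 | step 11 | 21-membered macrocyclic cycloalkene, trimethyl ether (E/Z mixture) | COc1cc2cc(c1)Oc1cc(OC)cc(c1OC)CCCCCCC=CCCCCCC2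
F7 | step 11 | saturated macrocyclic trimethyl ether (OMe on ring A, at B3 and at B6) | COc1cc2cc(c1)Oc1cc(OC)cc(c1OC)CCCCCCCCCCCCCC2
F8 | step 10 | pentacarbonyl{17-[3-(ethynyloxy)-5-methoxyphenyl]-3-hydroxy-1-methoxyheptadecylidene}chromium (racemic) | COC(CC(O)CCCCCCCCCCCCCCc1cc(OC)cc(OC#C)c1)=[Cr](=C=O)(=C=O)(=C=O)(=C=O)=C=O
F9 | step 7 | tert-butyl({15-[3-{[(E)-1,2-dichloroethenyl]oxy}-5-methoxyphenyl]pentadecyl}oxy)dimethylsilane | COc1cc(O/C(Cl)=C\Cl)cc(CCCCCCCCCCCCCCCO[Si](C)(C)C(C)(C)C)c1
F10 | step 7 | tert-butyl({15-[3-(ethynyloxy)-5-methoxyphenyl]pentadecyl}oxy)dimethylsilane | COc1cc(OC#C)cc(CCCCCCCCCCCCCCCO[Si](C)(C)C(C)(C)C)c1
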